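The side chain on C6 of ring A ends in a C6'' carbinol flanked by the C7''=C8'' methylidene. Read backwards, this is the allylically transposed form of an (E)-C6''=C7'' alkene whose C8'' carries a hydroxyl. Everything therefore rests on epoxidising that one alkene late, on the intact flavanone: a titanium–tartrate, hydroxyl-anchored oxygen transfer builds the oxirane (C6''–O, C7''–O) and sets C6'' as R in a single operation, and iodide formation plus zinc then moves the alkene to C7''=C8''. The substrate is the fully MOM-protected (2S)-6-(8-hydroxygeranyl)flavanone, whose C8'' oxygen is installed on geranyl acetate at the outset and whose C2 centre comes from a rhodium-catalysed aryl addition to a 6-substituted chromone.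

Key step: step 16

Remark (numbering and shorthand): side-chain carbons run C1'' (on C6 of ring A) to C8''; "silyloxygeranyl" means the (2E,6E)-8-[(tert-butyldiphenylsilyl)oxy]-3,7-dimethylocta-2,6-dien-1-yl group and MOM means methoxymethyl.
Assumption: commercial geranyl acetate is the pure (E)-isomer, and the rhodium/(S)-bisphosphine catalyst of step 14 is taken to show on the chromone the facial sense it shows on six-membered cyclic enones (aryl delivered to give 2S); the antipodal ligand is used if a first run proves otherwise.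

Step 1
Reactants: 1 geranyl acetate
Product: 2 (2E,6E)-8-hydroxy-3,7-dimethylocta-2,6-dien-1-yl acetate
Conditions: SeO2 (0.3 equiv), t-BuOOH (3 equiv), salicylic acid (0.1 equiv), CH2Cl2, 0 °C → rt; stopped at partial conversion, 1 recovered
Reagents that add atoms: selenium dioxide, O=[Se]=O (transfers the oxygen); tert-butyl hydroperoxide, CC(C)(C)OO (stoichiometric oxygen source)
Why: Riley-type allylic hydroxylation (ene reaction followed by [2,3]-sigmatropic shift) takes place at the terminal alkene because the C2=C3 alkene is deactivated by the allylic acetate, and it selects the methyl group trans to the chain, so the product should be the (6E)-alcohol.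

Step 2
Reactants: 2 (2E,6E)-8-hydroxy-3,7-dimethylocta-2,6-dien-1-yl acetate
Product: 3 (2E,6E)-8-[(tert-butyldiphenylsilyl)oxy]-3,7-dimethylocta-2,6-dien-1-yl acetate
Conditions: t-BuPh2SiCl, imidazole, DMF, 0 °C → rt
Reagents that add atoms: tert-butyl(chloro)diphenylsilane, CC(C)(C)[Si](Cl)(c1ccccc1)c1ccccc1
Why: Silylation of the primary allylic alcohol gives an ether chosen because it must outlast the fluoride treatment of step 8 and can be removed without base in step 15.

Step 3
Reactants: 3 (2E,6E)-8-[(tert-butyldiphenylsilyl)oxy]-3,7-dimethylocta-2,6-dien-1-yl acetate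
Product: 4 (2E,6E)-8-[(tert-butyldiphenylsilyl)oxy]-3,7-dimethylocta-2,6-dien-1-ol
Conditions: K2CO3 (0.2 equiv), MeOH, 0 °C → rt
Reagents that add atoms: none
Why: Zemplén-type methanolysis of the acetate with catalytic carbonate leaves the silyl ether and both alkenes untouched.

Step 4
Reactants: 4 (2E,6E)-8-[(tert-butyldiphenylsilyl)oxy]-3,7-dimethylocta-2,6-dien-1-ol
Product: 5 (2E,6E)-1-bromo-8-[(tert-butyldiphenylsilyl)oxy]-3,7-dimethylocta-2,6-diene
Conditions: CBr4, PPh3, CH2Cl2, −20 → 0 °C; used without storage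
Reagents that add atoms: tetrabromomethane, BrC(Br)(Br)Br
Why: Appel bromination proceeds by SN2 displacement at the primary allylic carbon under neutral conditions, so neither allylic transposition nor E/Z scrambling should occur and the silyl ether survives.

Step 5
Reactants: 6 phloroglucinol
Product: 7 3,5-bis(methoxymethoxy)phenol
Conditions: MOMCl (2.1 equiv), i-Pr2NEt, CH2Cl2/DMF, 0 °C → rt; chromatographic separation
Reagents that add atoms: chloromethyl methyl ether, COCCl
Why: O-Alkylation of the phenoxides with two equivalents of the chloromethyl ether makes the bis-ether the main component of a statistical mixture, from which it is separated (the mono-ether is recycled).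

Step 6
Reactants: 7 3,5-bis(methoxymethoxy)phenol
Product: 8 [3,5-bis(methoxymethoxy)phenoxy]triisopropylsilane
Conditions: i-Pr3SiCl, imidazole, DMF, rt
Reagents that add atoms: chlorotri(propan-2-yl)silane, CC(C)[Si](Cl)(C(C)C)C(C)C
Why: Silylation of the remaining phenol gives a bulky ether that neither directs lithiation nor allows it at the adjacent carbons, which marks the oxygen that will become O1 as different from the two that will flank the side chain.

Step 7
Reactants: 8 [3,5-bis(methoxymethoxy)phenoxy]triisopropylsilane; 5 (2E,6E)-1-bromo-8-[(tert-butyldiphenylsilyl)oxy]-3,7-dimethylocta-2,6-diene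
Product: 10 [3,5-bis(methoxymethoxy)-4-(silyloxygeranyl)phenoxy]triisopropylsilane, via aryllithium 9 (not isolated)
Conditions: n-BuLi (1.1 equiv), THF, 0 °C; then CuI (10 mol%), 5, −78 → 0 °C
Reagents that add atoms: none
Why: Directed ortho-metalation, in which the two MOM ethers cooperatively steer n-BuLi to the C–H between them, is followed by copper-catalysed SN2 allylation of the aryllithium at the primary carbon of 5, which forms the future C6–C1'' bond para to the silyloxy group without allylic transposition or loss of E geometry.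

Step 8
Reactants: 10 [3,5-bis(methoxymethoxy)-4-(silyloxygeranyl)phenoxy]triisopropylsilane
Product: 11 3,5-bis(methoxymethoxy)-4-(silyloxygeranyl)phenol
Conditions: Bu4NF (1.05 equiv), THF, 0 °C, 15 min
Reagents that add atoms: none
Why: Fluoride desilylation cleaves the aryl silyl ether (phenoxide leaving group) within minutes at 0 °C, conditions under which the primary alkyl tert-butyldiphenylsilyl ether is inert.

Step 9
Reactants: 11 3,5-bis(methoxymethoxy)-4-(silyloxygeranyl)phenol
Product: 12 6-hydroxy-2,4-bis(methoxymethoxy)-3-(silyloxygeranyl)benzaldehyde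
Conditions: MgCl2 (2 equiv), Et3N (4 equiv), (CH2O)n (6 equiv), MeCN, reflux
Reagents that add atoms: formaldehyde (as paraformaldehyde), C=O
Why: In the Casnati–Skattebøl ortho-formylation the magnesium phenoxide delivers formaldehyde only to an ortho carbon (the two are equivalent by symmetry) and a second formaldehyde oxidises the benzylic alkoxide by hydride transfer, all in a basic medium that leaves the acetals and the silyl ether intact.

Step 10
Reactants: 12 6-hydroxy-2,4-bis(methoxymethoxy)-3-(silyloxygeranyl)benzaldehyde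
Product: 13 rac-1-[6-hydroxy-2,4-bis(methoxymethoxy)-3-(silyloxygeranyl)phenyl]prop-2-yn-1-ol
Conditions: HC≡CMgBr (3 equiv), THF, −20 → 0 °C; aq NH4Cl; crude product used directly
Reagents that add atoms: ethynylmagnesium bromide, C#C[Mg]Br
Why: Grignard addition of the acetylide to the aldehyde follows deprotonation of the phenol by the first equivalent, and the carbinol centre, formed racemic, is erased in step 11, which is why the acid-sensitive diol is carried on crude.

Step 11
Reactants: 13 rac-1-[6-hydroxy-2,4-bis(methoxymethoxy)-3-(silyloxygeranyl)phenyl]prop-2-yn-1-ol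
Product: 15 5,7-bis(methoxymethoxy)-6-(silyloxygeranyl)-4H-chromen-4-one, via ynone 14 (not isolated)
Conditions: MnO2 (activated, 15 equiv), CH2Cl2, rt; filter; then K2CO3 (0.2 equiv), acetone, rt
Reagents that add atoms: none
Why: MnO2 oxidises the benzylic propargylic carbinol to the ynone and the ortho phenoxide then adds 6-endo-dig to the terminal alkyne carbon (intramolecular oxa-Michael addition), and because the only free phenol is the one para to the side chain the pyranone can close in one direction only, placing the chain at C6 and not at C8.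

Step 12
Reactants: 16 3-methoxycatechol
Product: 17 1-methoxy-2,3-bis(methoxymethoxy)benzene
Conditions: MOMCl (2.5 equiv), i-Pr2NEt, CH2Cl2, 0 °C → rt
Reagents that add atoms: chloromethyl methyl ether, COCCl
Why: Exhaustive O-alkylation of both catechol hydroxyls with the chloromethyl ether is a routine acetal protection.

Step 13
Reactants: 17 1-methoxy-2,3-bis(methoxymethoxy)benzene
Product: 19 [3-methoxy-4,5-bis(methoxymethoxy)phenyl]boronic acid, via pinacol boronate 18 (not isolated)
Conditions: [Ir(OMe)(cod)]2 (1.5 mol%), 4,4′-di-tert-butyl-2,2′-bipyridine (3 mol%), B2pin2 (1.0 equiv), THF, 80 °C; then NaIO4, NH4OAc, acetone/H2O, rt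
Reagents that add atoms: bis(pinacolato)diboron, CC1(C)OB(B2OC(C)(C)C(C)(C)O2)OC1(C)C; water, O
Why: Iridium-catalysed C–H borylation (Hartwig–Miyaura) is governed by sterics and therefore attacks C5, the only C–H of the 1,2,3-trisubstituted ring without an ortho substituent, and periodate cleavage of the pinacol then frees the boronic acid under buffered neutral conditions that spare the acetals.

Step 14
Reactants: 15 5,7-bis(methoxymethoxy)-6-(silyloxygeranyl)-4H-chromen-4-one; 19 [3-methoxy-4,5-bis(methoxymethoxy)phenyl]boronic acid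
Product: 20 (2S)-2-[3-methoxy-4,5-bis(methoxymethoxy)phenyl]-5,7-bis(methoxymethoxy)-6-(silyloxygeranyl)chroman-4-one
Conditions: [Rh(OH)(cod)]2 (3 mol%), (S)-MeO-F12-BIPHEP (7 mol%), 19 (3 equiv), toluene/H2O 10:1, 30 °C
Reagents that add atoms: none
Why: In this Hayashi–Miyaura asymmetric 1,4-addition the aryl–rhodium species (monovalent rhodium) formed by transmetalation inserts the chromone C2=C3 bond and the oxa-π-allyl is hydrolysed, the electron-poor bisphosphine speeding insertion into the poorly electrophilic chromone and limiting ring opening, while its (S) axial chirality controls the face and is expected to set C2 as S.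

Step 15
Reactants: 20 (2S)-2-[3-methoxy-4,5-bis(methoxymethoxy)phenyl]-5,7-bis(methoxymethoxy)-6-(silyloxygeranyl)chroman-4-one
Product: 21 (2S)-6-[(2E,6E)-8-hydroxy-3,7-dimethylocta-2,6-dien-1-yl]-2-[3-methoxy-4,5-bis(methoxymethoxy)phenyl]-5,7-bis(methoxymethoxy)chroman-4-one
Conditions: HF·pyridine, pyridine, THF, 0 °C → rt
Reagents that add atoms: none
Why: Fluoride desilylation with pyridine-buffered HF is non-basic, so the flavanone should not open by retro-oxa-Michael reaction (C2 stays S) and the aryl MOM ethers are untouched.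

Step 16
Reactants: 21 (2S)-6-[(2E,6E)-8-hydroxy-3,7-dimethylocta-2,6-dien-1-yl]-2-[3-methoxy-4,5-bis(methoxymethoxy)phenyl]-5,7-bis(methoxymethoxy)chroman-4-one
Product: 22 (2S)-6-{(2E)-5-[(2R,3R)-3-(hydroxymethyl)-3-methyloxiran-2-yl]-3-methylpent-2-en-1-yl}-2-[3-methoxy-4,5-bis(methoxymethoxy)phenyl]-5,7-bis(methoxymethoxy)chroman-4-one, the (6''R,7''R)-epoxy alcohol
Conditions: Ti(OiPr)4 (0.6 equiv), D-(−)-diethyl tartrate (0.75 equiv), t-BuOOH (2 equiv, anhydrous, decane), 4 Å molecular sieves, CH2Cl2, −25 °C; 10% aq tartaric acid work-up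
Reagents that add atoms: tert-butyl hydroperoxide, CC(C)(C)OO
Why: The C8'' hydroxyl and tert-butyl hydroperoxide exchange onto the dimeric titanium tartrate complex, and the bound peroxide passes one oxygen atom concertedly and suprafacially to the C6''=C7'' π bond, so the oxirane closes by [2+1] oxygen-atom transfer with both C–O bonds formed on the same face and the E geometry carried over into a trans oxirane. The closest known reaction is the Katsuki–Sharpless asymmetric epoxidation of (E)-2-methylalk-2-en-1-ols, among its most reliable substrates. Both new stereocenters are set by the reagent: D-(−)-diethyl tartrate delivers oxygen to the face that gives the (2R,3R) epoxy alcohol, here 6''R,7''R, and the C2 centre, ten bonds away, has no influence. The step needs site selectivity between two trisubstituted alkenes, which the C8'' alkoxide anchor secures because the C2''=C3'' alkene has no ligating group and is inert to the titanium peroxide at −25 °C. It also needs the polyether substrate not to sequester titanium, which is why a sub-stoichiometric rather than a few-percent loading and molecular sieves are used, and the mild tartaric acid work-up keeps base away from the flavanone.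

Step 17
Reactants: 22 the (6''R,7''R)-epoxy alcohol
Product: 23 (2S)-6-{(2E)-5-[(2R,3S)-3-(iodomethyl)-3-methyloxiran-2-yl]-3-methylpent-2-en-1-yl}-2-[3-methoxy-4,5-bis(methoxymethoxy)phenyl]-5,7-bis(methoxymethoxy)chroman-4-one
Conditions: PPh3, I2, imidazole, CH2Cl2, 0 °C
Reagents that add atoms: iodine, II
Why: Garegg–Samuelsson iodination (Appel type) converts the primary alcohol into the iodide by SN2 displacement under buffered neutral conditions, leaving the oxirane and both of its stereocenters unchanged (the C7'' descriptor becomes S only because CH2I outranks C6'').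

Step 18
Reactants: 23 the epoxy iodide
Product: 24 (2S)-6-[(2E,6R)-6-hydroxy-3,7-dimethylocta-2,7-dien-1-yl]-2-[3-methoxy-4,5-bis(methoxymethoxy)phenyl]-5,7-bis(methoxymethoxy)chroman-4-one
Conditions: Zn dust (activated, 5 equiv), AcOH (3 equiv), EtOH, 0 °C → rt
Reagents that add atoms: none
Why: In this reductive β-elimination of a 2,3-epoxy iodide, zinc reduces the C8''–I bond and the resulting organozinc expels the oxirane oxygen, which forms C7''=C8'' and breaks C7''–O while the C6''–O bond, and hence the 6''R configuration, is never touched, and the aryl ketone and acetals are inert to zinc and acetic acid at room temperature.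

Step 19
Reactants: 24 the tetra-MOM allylic alcohol
Product: 26 (2S)-2-(3,4-dihydroxy-5-methoxyphenyl)-5,7-dihydroxy-6-[(2E,6R)-6-hydroxy-3,7-dimethylocta-2,7-dien-1-yl]chroman-4-one (CNP0144204.1), via pentakis-trimethylsilyl ether 25 (not isolated)
Conditions: TMSOTf (12 equiv), 2,2′-bipyridyl (18 equiv), CH3CN, 0 °C → rt; then H2O, rt
Reagents that add atoms: none
Why: In this silyl-transfer cleavage of aromatic MOM ethers the silyl triflate–bipyridyl reagent turns each aryl acetal into an aryl trimethylsilyl ether by passing the acetal carbon to bipyridyl, and water then hydrolyses all silyl ethers, so the four phenols are freed without protic acid (no addition of ring A hydroxyls across C2''=C3'', no ionisation of the allylic carbinol) and without base (no epimerisation at C2).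

Compound list
1 | geranyl acetate, (2E)-3,7-dimethylocta-2,6-dien-1-yl acetate | CC(C)=CCC/C(C)=C/COC(C)=O | starting material
2 | (2E,6E)-8-hydroxy-3,7-dimethylocta-2,6-dien-1-yl acetate | OC/C(C)=C/CC/C(C)=C/COC(C)=O | intermediate
3 | (2E,6E)-8-[(tert-butyldiphenylsilyl)oxy]-3,7-dimethylocta-2,6-dien-1-yl acetate | CC(C)(C)[Si](OC/C(C)=C/CC/C(C)=C/COC(C)=O)(c1ccccc1)c1ccccc1 | intermediate
4 | (2E,6E)-8-[(tert-butyldiphenylsilyl)oxy]-3,7-dimethylocta-2,6-dien-1-ol | CC(C)(C)[Si](OC/C(C)=C/CC/C(C)=C/CO)(c1ccccc1)c1ccccc1 | intermediate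
5 | (2E,6E)-1-bromo-8-[(tert-butyldiphenylsilyl)oxy]-3,7-dimethylocta-2,6-diene | CC(C)(C)[Si](OC/C(C)=C/CC/C(C)=C/CBr)(c1ccccc1)c1ccccc1 | intermediate
6 | phloroglucinol | Oc1cc(O)cc(O)c1 | starting material
7 | 3,5-bis(methoxymethoxy)phenol | COCOc1cc(O)cc(OCOC)c1 | intermediate
8 | [3,5-bis(methoxymethoxy)phenoxy]triisopropylsilane | COCOc1cc(O[Si](C(C)C)(C(C)C)C(C)C)cc(OCOC)c1 | intermediate
9 | 2,6-bis(methoxymethoxy)-4-(triisopropylsilyloxy)phenyllithium (formed in the flask) | [Li]c1c(OCOC)cc(O[Si](C(C)C)(C(C)C)C(C)C)cc1OCOC | intermediate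
10 | [3,5-bis(methoxymethoxy)-4-(silyloxygeranyl)phenoxy]triisopropylsilane | CC(C)(C)[Si](OC/C(C)=C/CC/C(C)=C/Cc1c(OCOC)cc(O[Si](C(C)C)(C(C)C)C(C)C)cc1OCOC)(c1ccccc1)c1ccccc1 | intermediate
11 | 3,5-bis(methoxymethoxy)-4-(silyloxygeranyl)phenol | CC(C)(C)[Si](OC/C(C)=C/CC/C(C)=C/Cc1c(OCOC)cc(O)cc1OCOC)(c1ccccc1)c1ccccc1 | intermediate
12 | 6-hydroxy-2,4-bis(methoxymethoxy)-3-(silyloxygeranyl)benzaldehyde | CC(C)(C)[Si](OC/C(C)=C/CC/C(C)=C/Cc1c(OCOC)cc(O)c(C=O)c1OCOC)(c1ccccc1)c1ccccc1 | intermediate
13 | rac-1-[6-hydroxy-2,4-bis(methoxymethoxy)-3-(silyloxygeranyl)phenyl]prop-2-yn-1-ol | CC(C)(C)[Si](OC/C(C)=C/CC/C(C)=C/Cc1c(OCOC)cc(O)c(C(O)C#C)c1OCOC)(c1ccccc1)c1ccccc1 | intermediate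
14 | 1-[6-hydroxy-2,4-bis(methoxymethoxy)-3-(silyloxygeranyl)phenyl]prop-2-yn-1-one (formed in the flask) | CC(C)(C)[Si](OC/C(C)=C/CC/C(C)=C/Cc1c(OCOC)cc(O)c(C(=O)C#C)c1OCOC)(c1ccccc1)c1ccccc1 | intermediate
15 | 5,7-bis(methoxymethoxy)-6-(silyloxygeranyl)-4H-chromen-4-one | CC(C)(C)[Si](OC/C(C)=C/CC/C(C)=C/Cc1c(OCOC)cc2occc(=O)c2c1OCOC)(c1ccccc1)c1ccccc1 | intermediate
16 | 3-methoxycatechol | COc1cccc(O)c1O | starting material
17 | 1-methoxy-2,3-bis(methoxymethoxy)benzene | COCOc1cccc(OC)c1OCOC | intermediate
18 | 2-[3-methoxy-4,5-bis(methoxymethoxy)phenyl]-4,4,5,5-tetramethyl-1,3,2-dioxaborolane (formed in the flask) | COCOc1cc(B2OC(C)(C)C(C)(C)O2)cc(OC)c1OCOC | intermediate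
19 | [3-methoxy-4,5-bis(methoxymethoxy)phenyl]boronic acid | COCOc1cc(B(O)O)cc(OC)c1OCOC | intermediate
20 | (2S)-2-[3-methoxy-4,5-bis(methoxymethoxy)phenyl]-5,7-bis(methoxymethoxy)-6-(silyloxygeranyl)chroman-4-one | CC(C)(C)[Si](OC/C(C)=C/CC/C(C)=C/Cc1c(OCOC)cc2c(c1OCOC)C(=O)C[C@@H](c1cc(OCOC)c(OCOC)c(OC)c1)O2)(c1ccccc1)c1ccccc1 | intermediate
21 | (2S)-6-[(2E,6E)-8-hydroxy-3,7-dimethylocta-2,6-dien-1-yl]-2-[3-methoxy-4,5-bis(methoxymethoxy)phenyl]-5,7-bis(methoxymethoxy)chroman-4-one (key-step precursor) | OC/C(C)=C/CC/C(C)=C/Cc1c(OCOC)cc2c(c1OCOC)C(=O)C[C@@H](c1cc(OCOC)c(OCOC)c(OC)c1)O2 | intermediate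
22 | (2S)-6-{(2E)-5-[(2R,3R)-3-(hydroxymethyl)-3-methyloxiran-2-yl]-3-methylpent-2-en-1-yl}-2-[3-methoxy-4,5-bis(methoxymethoxy)phenyl]-5,7-bis(methoxymethoxy)chroman-4-one, (6''R,7''R) (key-step product) | OC[C@@]1(C)O[C@@H]1CC/C(C)=C/Cc1c(OCOC)cc2c(c1OCOC)C(=O)C[C@@H](c1cc(OCOC)c(OCOC)c(OC)c1)O2 | intermediate
23 | (2S)-6-{(2E)-5-[(2R,3S)-3-(iodomethyl)-3-methyloxiran-2-yl]-3-methylpent-2-en-1-yl}-2-[3-methoxy-4,5-bis(methoxymethoxy)phenyl]-5,7-bis(methoxymethoxy)chroman-4-one | IC[C@@]1(C)O[C@@H]1CC/C(C)=C/Cc1c(OCOC)cc2c(c1OCOC)C(=O)C[C@@H](c1cc(OCOC)c(OCOC)c(OC)c1)O2 | intermediate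
24 | (2S)-6-[(2E,6R)-6-hydroxy-3,7-dimethylocta-2,7-dien-1-yl]-2-[3-methoxy-4,5-bis(methoxymethoxy)phenyl]-5,7-bis(methoxymethoxy)chroman-4-one | C=C(C)[C@H](O)CC/C(C)=C/Cc1c(OCOC)cc2c(c1OCOC)C(=O)C[C@@H](c1cc(OCOC)c(OCOC)c(OC)c1)O2 | intermediate
25 | pentakis(trimethylsilyl) ether of the target, silylated at O5, O7, O3', O4' and O6'' (formed in the flask) | C=C(C)[C@H](O[Si](C)(C)C)CC/C(C)=C/Cc1c(O[Si](C)(C)C)cc2c(c1O[Si](C)(C)C)C(=O)C[C@@H](c1cc(O[Si](C)(C)C)c(O[Si](C)(C)C)c(OC)c1)O2 | intermediate
26 | (2S)-2-(3,4-dihydroxy-5-methoxyphenyl)-5,7-dihydroxy-6-[(2E,6R)-6-hydroxy-3,7-dimethylocta-2,7-dien-1-yl]chroman-4-one, CNP0144204.1 | C=C(C)[C@H](O)CC/C(C)=C/Cc1c(O)cc2c(c1O)C(=O)C[C@@H](c1cc(O)c(O)c(OC)c1)O2 | target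

Total step count: 19
Longest linear sequence: 15 steps (1–4, 7–11, 14–19, from geranyl acetate)

Steps most likely to fail

Step 14. What may go wrong: insertion of the chromone into the aryl–rhodium bond is slow for this electron-rich, peri-alkoxylated acceptor, so protodeboronation of 19 and β-aryloxide elimination from the rhodium enolate (opening of ring C) can outrun product formation, and face selection may be incomplete. Fallback, setting out from 15 (with 19) and returning at 20: catalyst control is given up in favour of resolution. The addition is run without chiral ligand with the most active catalyst, [Rh(OH)(cod)]2 in dioxane/H2O at 60 °C, to give the racemic flavanone F1, which is resolved by preparative HPLC on an amylose tris(3,5-dimethylphenylcarbamate) phase. The (2S)-enantiomer is 20 and the (2R)-enantiomer F2 is set aside.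

Step 16. What may go wrong: the many ether and carbonyl oxygens may hold titanium away from the tartrate assembly so that turnover stalls, or face selection may be incomplete and leave an oxirane epimer that cannot be separated. Fallback, setting out from 21 and returning at 24: the C6'' centre is set by ketone reduction instead of by oxygen transfer. Hydroxyl-directed epoxidation with VO(acac)2 (cat.) and t-BuOOH in CH2Cl2 gives, with site selectivity but no face control, the trans-epoxy alcohol mixture F3. PPh3/I2/imidazole converts it into the epoxy iodide mixture F4, and Zn/AcOH gives the C6''-epimeric allylic alcohol mixture F5. Dess–Martin oxidation (NaHCO3, CH2Cl2) gives the isopropenyl ketone F6. Corey–Bakshi–Shibata reduction with (S)-2-methyl-CBS-oxazaborolidine and catecholborane in toluene at −78 °C should then give 24. It should reduce only the enone carbonyl, because the C4 carbonyl is a deactivated, doubly ortho-substituted aryl ketone, and the isopropenyl group acts as the large substituent, which should give 6''R.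

Step 11. What may go wrong: MnO2 may attack the electron-rich phenol in competition with the carbinol (oxidative coupling, quinone-methide formation from the ortho-hydroxybenzyl alcohol), or the ynone may close 5-exo to the benzofuranone or oligomerise. Fallback, setting out from phenol 11 and returning at 15 (it replaces steps 9–11): the carbonyl carbon is brought in by aryllithium acylation, with no benzylic alcohol and no oxidation. Dihydropyran/PPTS gives the tetrahydropyranyl ether F7. Ortho-lithiation between the tetrahydropyranyloxy and MOM groups (n-BuLi, THF, 0 °C) and Weinreb acylation with N-methoxy-N-methylacetamide give the acetophenone F8. Condensation with N,N-dimethylformamide dimethyl acetal (toluene, 90 °C) gives the enaminone F9. PPTS in MeOH at 50 °C removes the tetrahydropyranyl group to give the phenol enaminone F10, which closes with loss of dimethylamine to chromone 15.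

Further compounds
F1 | step 14 | racemic 2-[3-methoxy-4,5-bis(methoxymethoxy)phenyl]-5,7-bis(methoxymethoxy)-6-(silyloxygeranyl)chroman-4-one | CC(C)(C)[Si](OC/C(C)=C/CC/C(C)=C/Cc1c(OCOC)cc2c(c1OCOC)C(=O)CC(c1cc(OCOC)c(OCOC)c(OC)c1)O2)(c1ccccc1)c1ccccc1
F2 | step 14 | (2R)-2-[3-methoxy-4,5-bis(methoxymethoxy)phenyl]-5,7-bis(methoxymethoxy)-6-(silyloxygeranyl)chroman-4-one | CC(C)(C)[Si](OC/C(C)=C/CC/C(C)=C/Cc1c(OCOC)cc2c(c1OCOC)C(=O)C[C@H](c1cc(OCOC)c(OCOC)c(OC)c1)O2)(c1ccccc1)c1ccccc1
F3 | step 16 | (2S)-flavanone 6'',7''-trans-epoxy alcohol, both oxirane configurations (22 and its 6''S,7''S isomer) | OCC1(C)OC1CC/C(C)=C/Cc1c(OCOC)cc2c(c1OCOC)C(=O)C[C@@H](c1cc(OCOC)c(OCOC)c(OC)c1)O2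
F4 | step 16 | (2S)-flavanone 6'',7''-trans-epoxy iodide, both oxirane configurations | ICC1(C)OC1CC/C(C)=C/Cc1c(OCOC)cc2c(c1OCOC)C(=O)C[C@@H](c1cc(OCOC)c(OCOC)c(OC)c1)O2
F5 | step 16 | (2S)-6-[(2E,6RS)-6-hydroxy-3,7-dimethylocta-2,7-dien-1-yl]-2-[3-methoxy-4,5-bis(methoxymethoxy)phenyl]-5,7-bis(methoxymethoxy)chroman-4-one (24 and its 6''-epimer) | C=C(C)C(O)CC/C(C)=C/Cc1c(OCOC)cc2c(c1OCOC)C(=O)C[C@@H](c1cc(OCOC)c(OCOC)c(OC)c1)O2
F6 | step 16 | (2S)-6-[(2E)-3,7-dimethyl-6-oxoocta-2,7-dien-1-yl]-2-[3-methoxy-4,5-bis(methoxymethoxy)phenyl]-5,7-bis(methoxymethoxy)chroman-4-one | C=C(C)C(=O)CC/C(C)=C/Cc1c(OCOC)cc2c(c1OCOC)C(=O)C[C@@H](c1cc(OCOC)c(OCOC)c(OC)c1)O2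
F7 | step 11 | 2-[3,5-bis(methoxymethoxy)-4-(silyloxygeranyl)phenoxy]oxane (racemic tetrahydropyranyl ether of 11) | CC(C)(C)[Si](OC/C(C)=C/CC/C(C)=C/Cc1c(OCOC)cc(OC2CCCCO2)cc1OCOC)(c1ccccc1)c1ccccc1
F8 | step 11 | 1-[2,4-bis(methoxymethoxy)-6-(oxan-2-yloxy)-3-(silyloxygeranyl)phenyl]ethan-1-one | CC(C)(C)[Si](OC/C(C)=C/CC/C(C)=C/Cc1c(OCOC)cc(OC2CCCCO2)c(C(C)=O)c1OCOC)(c1ccccc1)c1ccccc1
F9 | step 11 | (2E)-1-[2,4-bis(methoxymethoxy)-6-(oxan-2-yloxy)-3-(silyloxygeranyl)phenyl]-3-(dimethylamino)prop-2-en-1-one | CC(C)(C)[Si](OC/C(C)=C/CC/C(C)=C/Cc1c(OCOC)cc(OC2CCCCO2)c(C(=O)/C=C/N(C)C)c1OCOC)(c1ccccc1)c1ccccc1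
F10 | step 11 | (2E)-3-(dimethylamino)-1-[6-hydroxy-2,4-bis(methoxymethoxy)-3-(silyloxygeranyl)phenyl]prop-2-en-1-one | CC(C)(C)[Si](OC/C(C)=C/CC/C(C)=C/Cc1c(OCOC)cc(O)c(C(=O)/C=C/N(C)C)c1OCOC)(c1ccccc1)c1ccccc1
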